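Catalyst intermediate B stands at a fork, forward at 49 s⁻¹ or back at 2770 s⁻¹, far faster back than forward, so one visit goes on with a chance of 1.74 %: this is the forward chance, or commitment to catalysis.

    reagent + free catalyst → catalyst intermediate A (k1 = 18000 L mol⁻¹ s⁻¹)
    catalyst intermediate B → released group + catalyst intermediate C (k2 = 49 s⁻¹)
    free catalyst + added ligand ⇌ idle complex (K3 = 2.0 × 10⁵ L mol⁻¹, k3 = 5500 L mol⁻¹ s⁻¹)
    catalyst intermediate C → free catalyst + product (k4 = 470 s⁻¹)
    substrate + catalyst intermediate A ⇌ catalyst intermediate B (K5 = 940 L mol⁻¹, k5 = 2.6 × 10⁶ L mol⁻¹ s⁻¹)

in all of them: substrate 1.0 mM; reagent 1.00 equiv; free catalyst 0.1 mol%; time 50 s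
- north-east: added ligand 0.30 µM
- south: added ligand 0.60 µM
- south-west: added ligand 1.2 µM
- west: added ligand 2.5 µM
- north: added ligand 5.0 µM

* [product] at the end for north-east, south, south-west, west, north, in this order
* how the row runs (falls all the way / rises, then falls / rises all the way / falls, then rises / hardly changes)

- "hardly changes" means that all values lie within two and a half points (for a concentration: within two and a half percent of the largest)
- run time (north-east): 50 s

We follow one catalyst molecule round one turn at the charge; the charge is equimolar, so [substrate] and [reagent] fall together. Free catalyst waits 0.0556 s for reagent. Catalyst intermediate A waits briefly for substrate on each visit, but dividing that wait by the forward chance gives 0.0221 s per turn. The visits to catalyst intermediate B add up to 0.0204 s, and catalyst intermediate C takes 0.00213 s. One turn therefore lasts 0.100 s, and free catalyst holds 55.5 % of that time.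

Added ligand catches the catalyst during that free time. In the north flask we reckon the idle complex to balance at 35.7 % of the catalyst, and with a relaxation rate of 0.0427 s⁻¹ it approaches this over 23.4 s, which is shorter than the run. Averaged over the run, we reckon the idle share at 21.0 % in the north flask and 1.50 % in the north-east flask, with 2.97 % in the south flask, 5.79 % in the south-west flask and 11.5 % in the west flask, so we expect the row to fall as ligand rises.

With 1.00 µM of catalyst, and the whole turn stretching as [substrate] falls, the north-east flask makes 0.388 mM and the north flask 0.326 mM. The weak link is that stretching: 0.0777 s of the turn grows as [substrate] falls, but the 0.0225 s spent in catalyst intermediates B and C does not. Charging that fixed part to the product already estimated, and the rest to the logarithm of the fall in [substrate], we get a logarithm of 0.522 for north-east and 0.414 for north. We commit to 0.406 mM for north-east, 0.402 mM for south, 0.392 mM for south-west, 0.373 mM for west and 0.339 mM for north, a row that falls all the way.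

The forecast gives 0.404 mM, 0.399 mM, 0.389 mM, 0.37 mM and 0.338 mM, a row that falls all the way, on the ground that “product falls steadily but modestly as ligand increases”.

The simulation gives 0.403 mM, 0.399 mM, 0.389 mM, 0.370 mM and 0.337 mM, and the row falls all the way.

The largest single effect on [product] in the north-east flask is the length of the run , with 0.403 mM at 50.0 s against 0.997 mM at 500 s. Within the run, part of what holds the north-east flask back is the return of catalyst intermediate B to substrate and catalyst intermediate A. The forward chance reads this in the north-east flask at 50.0 s: with substrate at 59.6 %, it puts A over B at 1.82, and the flask holds 23.7 % against 13.0 %. Without the return the chance becomes certainty, A's wait shrinks to 3.85 × 10⁻⁴ s, and our sum gives 0.500 mM, while that north-east run reaches 0.492 mM.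

The numbers are those of an exercise, and the outcome is calculated.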